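Everything rests on one disconnection: the bond from furan carbon C6 to the methylene C7 that sits next to the tertiary carbinol C8. A ring carbon joined through CH2 to a C(OH)(CH3) unit is what an arene leaves when it opens a 2-methyl-2-alkyl oxirane at its unsubstituted end. A nickel-catalysed reductive coupling of the C6 bromide with the C7–C8 epoxide therefore closes the 13-membered ring (C1 to C14 through the furan oxygen) and unveils the C8 hydroxyl in one operation. The precursor is an open chain with a methyl 5-bromofuran-3-carboxylate at one end and an (S)-configured oxirane at the other, the E-enoate and the C10 and C11 silyl ethers already in place.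

Key step: step 17

Remarks on the chemistry
- Numbering: C1 (CH bearing isopropenyl), C2 (CH2), furan C3 (bonded to C2), C4 (CO2Me), C5 (H), C6, then C7 (CH2), C8 (C(OH)CH3), C9 (CH2), C10, C11, C12 (CO2Me), C13 (=CH), C14 (CH2, back to C1).
- Stereochemical check: the target is 1S, 8R, 11S with C12=C13 E (ester trans to C14). The seco epoxide must be 8S; the C8–O bond is kept, and the descriptor reads S while C10 is an ether and R once C10 is a ketone. No structure needed correction.
- C1 and both of its arms come from (S)-(+)-carvone: its carbonyl carbon becomes C3 and its β-carbon C13.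
- C10 is carried as a (10R) triethylsilyl ether. The group goes on under neutral conditions beside the acid-sensitive oxirane and comes off without an oxidant. C10 ends as the ketone, so its configuration does not reach the target.
- Assumption: in step 15 the (S,S)-ligand is taken as the antipode that delivers oxygen to the alkene face giving 8S; if the sense is the reverse, the (R,R)-ligand is used.

Step 1
Reactants: 1 (S)-(+)-carvone
Product: 2 (1S,4S,6S)-1-methyl-4-(prop-1-en-2-yl)-7-oxabicyclo[4.1.0]heptan-2-one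
Conditions: 30% H2O2, NaOH (cat.), MeOH, 0 °C
Reagents that add atoms: hydrogen peroxide (OO)
Why: Weitz–Scheffer nucleophilic epoxidation attacks only the electron-poor enone alkene, anti to the isopropenyl group, which is left untouched; the two new centres are erased in step 2.

Step 2
Reactants: 2
Product: 3 (3S)-5-oxo-3-(prop-1-en-2-yl)pentanoic acid
Conditions: H5IO6 (2.5 equiv), THF/H2O, 0 → 25 °C
Reagents that add atoms: periodic acid (OI(=O)(O)(O)(O)O); water (O)
Why: Periodic acid hydrolyses the α,β-epoxy ketone to the keto diol and then carries out two Malaprade-type cleavages, which excise the methyl-bearing ring carbon as acetic acid and leave the former carbonyl carbon as the acid (C3) and the former β-carbon as the aldehyde (C13), the isopropenyl centre being untouched.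

Step 3
Reactants: 3
Product: 5 (3S)-5,5-dimethoxy-3-(prop-1-en-2-yl)pentanoic acid, via methyl ester acetal 4 (not isolated)
Conditions: HC(OMe)3, MeOH, p-TsOH (cat.), 25 °C; then LiOH, H2O, 25 °C; AcOH to pH 5
Reagents that add atoms: methanol (CO); trimethyl orthoformate (COC(OC)OC); lithium hydroxide ([Li+].[OH-])
Why: Acid-catalysed acetalisation with concurrent Fischer esterification masks the aldehyde, which would otherwise condense with the β-ketoester made next, and saponification in the same flask frees the acid without touching the acetal.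

Step 4
Reactants: 5; 6 Meldrum's acid
Product: 8 methyl (5S)-7,7-dimethoxy-3-oxo-5-(prop-1-en-2-yl)heptanoate, via acyl Meldrum's acid 7 (not isolated)
Conditions: DCC, DMAP, CH2Cl2, 0 → 25 °C; then MeOH, 65 °C
Reagents that add atoms: methanol (CO)
Why: Carbodiimide-mediated C-acylation of Meldrum's acid followed by methanolysis with loss of acetone and CO2 (Oikawa–Yonemitsu homologation) gives the methyl β-ketoester under near-neutral conditions that spare the acetal.

Step 5
Reactants: 8; 9 chloroacetaldehyde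
Product: 11 methyl 2-[(2R)-4,4-dimethoxy-2-(prop-1-en-2-yl)butyl]furan-3-carboxylate, via hydroxydihydrofuran 10 (not isolated)
Conditions: ClCH2CHO (50% aq.), pyridine, 50 °C
Reagents that add atoms: none
Why: Feist–Benary annulation, in which aldol addition of the β-ketoester carbon to the aldehyde, O-alkylation with loss of chloride and dehydration give the 2-alkylfuran-3-carboxylate while the pyridine buffer keeps the acetal intact.

Step 6
Reactants: 11
Product: 13 methyl 5-bromo-2-[(2R)-4-oxo-2-(prop-1-en-2-yl)butyl]furan-3-carboxylate, via bromofuran acetal 12 (not isolated)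
Conditions: NBS (1.0 equiv), DMF, 0 °C, dark; then 1 M HCl, THF, 25 °C
Reagents that add atoms: N-bromosuccinimide (O=C1CCC(=O)N1Br); water (O)
Why: Electrophilic aromatic bromination should take the only free α-position of the furan (C6), which is more nucleophilic than the isolated isopropenyl group, and dilute acid then hydrolyses the dimethyl acetal to the C13 aldehyde.

Step 7
Reactants: 14 (4S)-4-benzyl-1,3-oxazolidin-2-one; 15 bromoacetyl bromide
Product: 16 (4S)-4-benzyl-3-(bromoacetyl)-1,3-oxazolidin-2-one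
Conditions: n-BuLi, THF, −78 °C; then 15, −78 → 0 °C
Reagents that add atoms: none
Why: N-acylation of the lithiated oxazolidinone by the acid bromide is the standard preparation of an Evans imide.

Step 8
Reactants: 17 methyl 2-(diethoxyphosphoryl)acetate; 16
Product: 18 methyl 4-[(4S)-4-benzyl-2-oxo-1,3-oxazolidin-3-yl]-2-(diethoxyphosphoryl)-4-oxobutanoate (both C2 epimers)
Conditions: NaH, THF, 0 °C; then 16, 0 → 25 °C
Reagents that add atoms: none
Why: SN2 alkylation of the soft sodium phosphonoacetate carbanion at the α-bromo imide gives the succinate-type phosphonate that carries C10–C12 and the auxiliary.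

Step 9
Reactants: 13; 18
Product: 19 methyl 2-[(2S,4E)-7-[(4S)-4-benzyl-2-oxo-1,3-oxazolidin-3-yl]-5-(methoxycarbonyl)-7-oxo-2-(prop-1-en-2-yl)hept-4-en-1-yl]-5-bromofuran-3-carboxylate
Conditions: LiCl, DBU, MeCN, 0 → 25 °C
Reagents that add atoms: none
Why: Horner–Wadsworth–Emmons olefination under Masamune–Roush conditions, in which an α-substituted phosphonoacetate places the aldehyde-derived chain (C14) trans to the ester and so should give the E-alkylidene, the mild amine base sparing the imide and the enolisable aldehyde.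

Step 10
Reactants: 19
Product: 20 methyl 2-[(2S,4E,6S)-7-[(4S)-4-benzyl-2-oxo-1,3-oxazolidin-3-yl]-6-hydroxy-5-(methoxycarbonyl)-7-oxo-2-(prop-1-en-2-yl)hept-4-en-1-yl]-5-bromofuran-3-carboxylate
Conditions: NaN(SiMe3)2, THF, −78 °C; 2-(phenylsulfonyl)-3-phenyloxaziridine; AcOH, −78 °C
Reagents that add atoms: 2-(phenylsulfonyl)-3-phenyloxaziridine (O=S(=O)(c1ccccc1)N1OC1c1ccccc1)
Why: Evans asymmetric enolate hydroxylation, in which the chelated Z-sodium enolate of the imide is oxidised at C11 by the Davis oxaziridine on the face opposite the benzyl group, which with the (4S)-auxiliary sets 11S.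

Step 11
Reactants: 20
Product: 21 methyl 2-[(2S,4E,6S)-7-[(4S)-4-benzyl-2-oxo-1,3-oxazolidin-3-yl]-6-[(tert-butyldimethylsilyl)oxy]-5-(methoxycarbonyl)-7-oxo-2-(prop-1-en-2-yl)hept-4-en-1-yl]-5-bromofuran-3-carboxylate
Conditions: TBSOTf, 2,6-lutidine, CH2Cl2, −78 → 0 °C
Reagents that add atoms: tert-butyldimethylsilyl triflate (CC(C)(C)[Si](C)(C)OS(=O)(=O)C(F)(F)F)
Why: Silylation of the secondary α-hydroxy imide with a silyl triflate and a hindered pyridine base is a standard protection that leaves the esters, alkenes and bromofuran alone.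

Step 12
Reactants: 21
Product: 22 methyl 5-bromo-2-[(2S,4E,6S)-6-[(tert-butyldimethylsilyl)oxy]-7-hydroxy-5-(methoxycarbonyl)-2-(prop-1-en-2-yl)hept-4-en-1-yl]furan-3-carboxylate
Conditions: LiBH4, MeOH (1 equiv), THF, 0 °C
Reagents that add atoms: none
Why: Reductive removal of the Evans auxiliary, in which borohydride attacks the activated exocyclic imide carbonyl much faster than the hindered conjugated methyl esters and gives the primary C10 alcohol.

Step 13
Reactants: 22
Product: 23 methyl 5-bromo-2-[(2S,4E,6S)-6-[(tert-butyldimethylsilyl)oxy]-5-(methoxycarbonyl)-7-oxo-2-(prop-1-en-2-yl)hept-4-en-1-yl]furan-3-carboxylate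
Conditions: DMP, NaHCO3, CH2Cl2, 0 → 25 °C; used crude
Reagents that add atoms: none
Why: Buffered Dess–Martin oxidation gives the α-silyloxy aldehyde under non-basic conditions that should neither epimerise C11 nor move the C12=C13 double bond.

Step 14
Reactants: 23; 24 trimethyl(2-methylprop-2-en-1-yl)silane
Product: 25 methyl 5-bromo-2-[(2S,4E,6S,7R)-6-[(tert-butyldimethylsilyl)oxy]-7-hydroxy-5-(methoxycarbonyl)-9-methyl-2-(prop-1-en-2-yl)deca-4,9-dien-1-yl]furan-3-carboxylate
Conditions: BF3·OEt2, CH2Cl2, −78 °C; aq. NaHCO3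
Reagents that add atoms: none
Why: Hosomi–Sakurai methallylation under non-chelating BF3 activation follows the polar Felkin–Anh model and should give the 10,11-anti (10R) homoallylic alcohol, while esters, enoate and bromofuran do not react at −78 °C.

Step 15
Reactants: 25
Product: 26 methyl 5-bromo-2-[(2S,4E,6S,7R)-6-[(tert-butyldimethylsilyl)oxy]-7-hydroxy-5-(methoxycarbonyl)-8-[(2S)-2-methyloxiran-2-yl]-2-(prop-1-en-2-yl)oct-4-en-1-yl]furan-3-carboxylate
Conditions: VO(OiPr)3 (cat.), (S,S)-bishydroxamic acid ligand from cyclohexane-1,2-diamine (cat.), cumene hydroperoxide, toluene, 0 → 25 °C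
Reagents that add atoms: cumene hydroperoxide (CC(C)(OO)c1ccccc1)
Why: Hydroxyl-directed vanadium-catalysed asymmetric epoxidation of a homoallylic alcohol, in which the C10 alkoxide binds the chiral bishydroxamate–vanadium peroxide so that only the C7=C8 alkene is oxidised (isopropenyl, enoate and furan are not) and the ligand dictates the 8S face.

Step 16
Reactants: 26
Product: 27 methyl 5-bromo-2-[(2S,4E,6S,7R)-6-[(tert-butyldimethylsilyl)oxy]-5-(methoxycarbonyl)-8-[(2S)-2-methyloxiran-2-yl]-2-(prop-1-en-2-yl)-7-[(triethylsilyl)oxy]oct-4-en-1-yl]furan-3-carboxylate (seco bromofuran epoxide)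
Conditions: TESCl, imidazole, DMAP (cat.), DMF, 25 °C
Reagents that add atoms: chlorotriethylsilane (CC[Si](Cl)(CC)CC)
Why: Silylation of the secondary alcohol under neutral imidazole conditions is tolerated by the acid-sensitive 2,2-disubstituted oxirane and removes a hydroxyl that could otherwise attack C7 during ring closure.

Step 17
Reactants: 27
Product: 29 dimethyl (1S,8S,10R,11S,12E)-11-[(tert-butyldimethylsilyl)oxy]-8-hydroxy-8-methyl-1-(prop-1-en-2-yl)-10-[(triethylsilyl)oxy]-3,6-epoxycyclotetradeca-3,5,12-triene-4,12-dicarboxylate, via iodohydrin 28 (not isolated)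
Conditions: NiBr2(dme) (20 mol%), 2,2'-bipyridine (20 mol%), NaI (50 mol%), Et3N·HCl (1.5 equiv), Zn dust (3 equiv), DMPU, 25 °C, syringe-pump addition of 27 to 2 mM
Reagents that add atoms: none
Why: Proposed new method: iodide, assisted by the mild acid Et3N·HCl, opens the oxirane of 27 at the unhindered C7 methylene to iodohydrin 28, zerovalent nickel inserts into the activated C6–Br bond of the ester-bearing furan, the C7 radical released from the iodide by halogen abstraction is captured by the furyl–nickel species, and reductive elimination forges C6–C7 while zinc returns nickel to its low-valent state. The closest known reaction is the intermolecular nickel/iodide co-catalysed reductive cross-electrophile coupling of aryl bromides with epoxides at their less hindered carbon, which has not been run as a ring closure. The 13-membered ring is closed end to end by intramolecular radical capture at nickel, with exo opening of the oxirane so that the oxygen stays outside the ring on C8. No stereocentre is formed, because the C8–O bond is never broken and the 8S arrangement of the epoxide is carried over. The step needs regioselection for C7 over C8, secured by SN2 attack of iodide at the CH2 terminus, chemoselection for the C6–Br bond, the only carbon–halogen bond present before the iodide forms, and ring closure over oligomerisation, favoured by slow addition at high dilution. Cyclisation of the primary C7 radical onto the C12=C13 enoate is the competing path that dilution cannot suppress and is the main risk.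

Step 18
Reactants: 29
Product: 30 dimethyl (1S,8S,10R,11S,12E)-11-[(tert-butyldimethylsilyl)oxy]-8,10-dihydroxy-8-methyl-1-(prop-1-en-2-yl)-3,6-epoxycyclotetradeca-3,5,12-triene-4,12-dicarboxylate
Conditions: PPTS, MeOH/CH2Cl2, 0 °C
Reagents that add atoms: none
Why: Acid-catalysed methanolysis cleaves the triethylsilyl ether far faster than the hindered tert-butyldimethylsilyl ether and so frees only the C10 hydroxyl.

Step 19
Reactants: 30
Product: 31 dimethyl (1S,8R,11S,12E)-11-[(tert-butyldimethylsilyl)oxy]-8-hydroxy-8-methyl-10-oxo-1-(prop-1-en-2-yl)-3,6-epoxycyclotetradeca-3,5,12-triene-4,12-dicarboxylate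
Conditions: DMP, NaHCO3, CH2Cl2, 0 °C
Reagents that add atoms: none
Why: Dess–Martin oxidation converts the secondary C10 alcohol into the ketone, the tertiary C8 alcohol cannot be oxidised, and the buffer guards against β-elimination of the new β-hydroxy ketone.

Step 20
Reactants: 31
Product: 32 dimethyl (1S,8R,11S,12E)-8,11-dihydroxy-8-methyl-10-oxo-1-(prop-1-en-2-yl)-3,6-epoxycyclotetradeca-3,5,12-triene-4,12-dicarboxylate (CNP0225662.1)
Conditions: HF·pyridine, pyridine, THF, 0 °C
Reagents that add atoms: none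
Why: Fluoride-mediated desilylation under buffered, weakly acidic conditions frees the C11 hydroxyl without enolising the α-ketol or dehydrating the β-hydroxy ketone.

Compound list
1 | (S)-(+)-carvone | CC1=CC[C@@H](CC1=O)C(C)=C | starting material
2 | (1S,4S,6S)-1-methyl-4-(prop-1-en-2-yl)-7-oxabicyclo[4.1.0]heptan-2-one (epoxide oxygen anti to isopropenyl) | C[C@]12O[C@H]1C[C@@H](CC2=O)C(C)=C | intermediate
3 | (3S)-5-oxo-3-(prop-1-en-2-yl)pentanoic acid | C=C(C)[C@H](CC(=O)O)CC=O | intermediate
4 | methyl (3S)-5,5-dimethoxy-3-(prop-1-en-2-yl)pentanoate | C=C(C)[C@H](CC(=O)OC)CC(OC)OC | intermediate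
5 | (3S)-5,5-dimethoxy-3-(prop-1-en-2-yl)pentanoic acid | C=C(C)[C@H](CC(=O)O)CC(OC)OC | intermediate
6 | Meldrum's acid (2,2-dimethyl-1,3-dioxane-4,6-dione) | CC1(C)OC(=O)CC(=O)O1 | starting material
7 | 5-[(3S)-5,5-dimethoxy-3-(prop-1-en-2-yl)pentanoyl]-2,2-dimethyl-1,3-dioxane-4,6-dione | C=C(C)[C@H](CC(=O)C1C(=O)OC(C)(C)OC1=O)CC(OC)OC | intermediate
8 | methyl (5S)-7,7-dimethoxy-3-oxo-5-(prop-1-en-2-yl)heptanoate | C=C(C)[C@H](CC(=O)CC(=O)OC)CC(OC)OC | intermediate
9 | chloroacetaldehyde | ClCC=O | starting material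
10 | methyl 2-[(2R)-4,4-dimethoxy-2-(prop-1-en-2-yl)butyl]-4-hydroxy-4,5-dihydrofuran-3-carboxylate (both carbinol epimers) | C=C(C)[C@H](CC1=C(C(=O)OC)C(O)CO1)CC(OC)OC | intermediate
11 | methyl 2-[(2R)-4,4-dimethoxy-2-(prop-1-en-2-yl)butyl]furan-3-carboxylate | C=C(C)[C@H](Cc1occc1C(=O)OC)CC(OC)OC | intermediate
12 | methyl 5-bromo-2-[(2R)-4,4-dimethoxy-2-(prop-1-en-2-yl)butyl]furan-3-carboxylate | C=C(C)[C@H](Cc1oc(Br)cc1C(=O)OC)CC(OC)OC | intermediate
13 | methyl 5-bromo-2-[(2R)-4-oxo-2-(prop-1-en-2-yl)butyl]furan-3-carboxylate | C=C(C)[C@H](Cc1oc(Br)cc1C(=O)OC)CC=O | intermediate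
14 | (4S)-4-benzyl-1,3-oxazolidin-2-one | O=C1N[C@@H](Cc2ccccc2)CO1 | starting material
15 | bromoacetyl bromide | BrCC(Br)=O | starting material
16 | (4S)-4-benzyl-3-(bromoacetyl)-1,3-oxazolidin-2-one | O=C(CBr)N1[C@@H](Cc2ccccc2)COC1=O | intermediate
17 | methyl 2-(diethoxyphosphoryl)acetate | CCOP(=O)(CC(=O)OC)OCC | starting material
18 | methyl 4-[(4S)-4-benzyl-2-oxo-1,3-oxazolidin-3-yl]-2-(diethoxyphosphoryl)-4-oxobutanoate (both C2 epimers) | CCOP(=O)(OCC)C(CC(=O)N1[C@@H](Cc2ccccc2)COC1=O)C(=O)OC | intermediate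
19 | methyl 2-[(2S,4E)-7-[(4S)-4-benzyl-2-oxo-1,3-oxazolidin-3-yl]-5-(methoxycarbonyl)-7-oxo-2-(prop-1-en-2-yl)hept-4-en-1-yl]-5-bromofuran-3-carboxylate | C=C(C)[C@H](Cc1oc(Br)cc1C(=O)OC)C/C=C(/C(=O)OC)CC(=O)N2[C@@H](Cc3ccccc3)COC2=O | intermediate
20 | methyl 2-[(2S,4E,6S)-7-[(4S)-4-benzyl-2-oxo-1,3-oxazolidin-3-yl]-6-hydroxy-5-(methoxycarbonyl)-7-oxo-2-(prop-1-en-2-yl)hept-4-en-1-yl]-5-bromofuran-3-carboxylate | C=C(C)[C@H](Cc1oc(Br)cc1C(=O)OC)C/C=C(/C(=O)OC)[C@H](O)C(=O)N2[C@@H](Cc3ccccc3)COC2=O | intermediate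
21 | methyl 2-[(2S,4E,6S)-7-[(4S)-4-benzyl-2-oxo-1,3-oxazolidin-3-yl]-6-[(tert-butyldimethylsilyl)oxy]-5-(methoxycarbonyl)-7-oxo-2-(prop-1-en-2-yl)hept-4-en-1-yl]-5-bromofuran-3-carboxylate | C=C(C)[C@H](Cc1oc(Br)cc1C(=O)OC)C/C=C(/C(=O)OC)[C@H](O[Si](C)(C)C(C)(C)C)C(=O)N2[C@@H](Cc3ccccc3)COC2=O | intermediate
22 | methyl 5-bromo-2-[(2S,4E,6S)-6-[(tert-butyldimethylsilyl)oxy]-7-hydroxy-5-(methoxycarbonyl)-2-(prop-1-en-2-yl)hept-4-en-1-yl]furan-3-carboxylate | C=C(C)[C@H](Cc1oc(Br)cc1C(=O)OC)C/C=C(/C(=O)OC)[C@H](O[Si](C)(C)C(C)(C)C)CO | intermediate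
23 | methyl 5-bromo-2-[(2S,4E,6S)-6-[(tert-butyldimethylsilyl)oxy]-5-(methoxycarbonyl)-7-oxo-2-(prop-1-en-2-yl)hept-4-en-1-yl]furan-3-carboxylate | C=C(C)[C@H](Cc1oc(Br)cc1C(=O)OC)C/C=C(/C(=O)OC)[C@H](O[Si](C)(C)C(C)(C)C)C=O | intermediate
24 | trimethyl(2-methylprop-2-en-1-yl)silane (methallyltrimethylsilane) | C=C(C)C[Si](C)(C)C | starting material
25 | methyl 5-bromo-2-[(2S,4E,6S,7R)-6-[(tert-butyldimethylsilyl)oxy]-7-hydroxy-5-(methoxycarbonyl)-9-methyl-2-(prop-1-en-2-yl)deca-4,9-dien-1-yl]furan-3-carboxylate | C=C(C)[C@H](Cc1oc(Br)cc1C(=O)OC)C/C=C(/C(=O)OC)[C@H](O[Si](C)(C)C(C)(C)C)[C@H](O)CC(C)=C | intermediate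
26 | methyl 5-bromo-2-[(2S,4E,6S,7R)-6-[(tert-butyldimethylsilyl)oxy]-7-hydroxy-5-(methoxycarbonyl)-8-[(2S)-2-methyloxiran-2-yl]-2-(prop-1-en-2-yl)oct-4-en-1-yl]furan-3-carboxylate | C=C(C)[C@H](Cc1oc(Br)cc1C(=O)OC)C/C=C(/C(=O)OC)[C@H](O[Si](C)(C)C(C)(C)C)[C@H](O)C[C@@]2(C)CO2 | intermediate
27 | methyl 5-bromo-2-[(2S,4E,6S,7R)-6-[(tert-butyldimethylsilyl)oxy]-5-(methoxycarbonyl)-8-[(2S)-2-methyloxiran-2-yl]-2-(prop-1-en-2-yl)-7-[(triethylsilyl)oxy]oct-4-en-1-yl]furan-3-carboxylate (seco bromofuran epoxide) | C=C(C)[C@H](Cc1oc(Br)cc1C(=O)OC)C/C=C(/C(=O)OC)[C@H](O[Si](C)(C)C(C)(C)C)[C@H](O[Si](CC)(CC)CC)C[C@@]2(C)CO2 | intermediate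
28 | iodohydrin of 27: oxirane opened to (8S)-C8(OH)(CH3)–C7H2I, all else unchanged | C=C(C)[C@H](Cc1oc(Br)cc1C(=O)OC)C/C=C(/C(=O)OC)[C@H](O[Si](C)(C)C(C)(C)C)[C@H](O[Si](CC)(CC)CC)C[C@](C)(O)CI | intermediate
29 | dimethyl (1S,8S,10R,11S,12E)-11-[(tert-butyldimethylsilyl)oxy]-8-hydroxy-8-methyl-1-(prop-1-en-2-yl)-10-[(triethylsilyl)oxy]-3,6-epoxycyclotetradeca-3,5,12-triene-4,12-dicarboxylate | C=C(C)[C@H]1C/C=C(/C(=O)OC)[C@H](O[Si](C)(C)C(C)(C)C)[C@H](O[Si](CC)(CC)CC)C[C@](C)(O)CC2=CC(C(=O)OC)=C(C1)O2 | intermediate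
30 | dimethyl (1S,8S,10R,11S,12E)-11-[(tert-butyldimethylsilyl)oxy]-8,10-dihydroxy-8-methyl-1-(prop-1-en-2-yl)-3,6-epoxycyclotetradeca-3,5,12-triene-4,12-dicarboxylate | C=C(C)[C@H]1C/C=C(/C(=O)OC)[C@H](O[Si](C)(C)C(C)(C)C)[C@H](O)C[C@](C)(O)CC2=CC(C(=O)OC)=C(C1)O2 | intermediate
31 | dimethyl (1S,8R,11S,12E)-11-[(tert-butyldimethylsilyl)oxy]-8-hydroxy-8-methyl-10-oxo-1-(prop-1-en-2-yl)-3,6-epoxycyclotetradeca-3,5,12-triene-4,12-dicarboxylate | C=C(C)[C@H]1C/C=C(/C(=O)OC)[C@H](O[Si](C)(C)C(C)(C)C)C(=O)C[C@](C)(O)CC2=CC(C(=O)OC)=C(C1)O2 | intermediate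
32 | dimethyl (1S,8R,11S,12E)-8,11-dihydroxy-8-methyl-10-oxo-1-(prop-1-en-2-yl)-3,6-epoxycyclotetradeca-3,5,12-triene-4,12-dicarboxylate (CNP0225662.1) | C=C(C)[C@H]1C/C=C(/C(=O)OC)[C@H](O)C(=O)C[C@](C)(O)CC2=CC(C(=O)OC)=C(C1)O2 | target

Total step count: 20.
Longest linear sequence: 18 steps from (S)-(+)-carvone (steps 1–6 and 9–20); steps 7 and 8 prepare phosphonate 18.

Steps most likely to fail

Step 17. The ring closure may lose to oligomerisation by intermolecular coupling, to simple reduction of the C6–Br bond, or to cyclisation of the C7 radical onto the C12=C13 enoate before it reaches nickel. The fallback sets out from 27 and comes back at 29, and replaces radical capture at nickel by a polar organometallic opening. Bromine–magnesium exchange at C6 with i-PrMgCl·LiCl (THF, −40 °C), which methyl esters tolerate at low temperature, would give the furylmagnesium chloride F1. Slow transfer of this solution into dilute THF containing CuI (cat.) at −30 → 0 °C should open the oxirane at C7, the usual site of copper-catalysed attack by aryl Grignard reagents on epoxides, and NH4Cl work-up would give 29.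

Step 15. Oxygen transfer may show poor facial selectivity if the preference of the (10R) substrate opposes that of the ligand, or may be slow at a hindered secondary carbinol. The fallback sets out from 25 and comes back at 26, and moves the stereocontrol from the catalyst to a chair-like cyclisation. Acylation with Boc2O and DMAP would give the tert-butyl carbonate F2. Treatment with IBr (toluene, −80 °C) should then close the six-membered cyclic iodocarbonate F3, in which the C10 substituent and the C7 iodomethyl group are cis; only the alkene that carries the internal carbonate nucleophile is trapped. K2CO3 in MeOH would cleave the carbonate and close the oxirane to give 26.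

Step 6. Bromination may stray to the isopropenyl group or to the furylic C2 methylene instead of staying on the ring. The fallback sets out from 11 and comes back at 13, and replaces electrophilic bromination by C–H borylation followed by halodeboronation. Iridium-catalysed borylation ([Ir(OMe)(cod)]2, 4,4'-di-tert-butyl-2,2'-bipyridine, B2pin2, THF, 60 °C) should take the only free furan α-position and give the C6 pinacol boronate F4. CuBr2 in MeOH/H2O would convert the boronate into the bromide 12, and the acid hydrolysis of step 6 would then give 13.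

Further compounds
F1 | step 17 | furylmagnesium chloride from 27 (C6–MgCl in place of C6–Br) | C=C(C)[C@H](Cc1oc([Mg]Cl)cc1C(=O)OC)C/C=C(/C(=O)OC)[C@H](O[Si](C)(C)C(C)(C)C)[C@H](O[Si](CC)(CC)CC)C[C@@]2(C)CO2
F2 | step 15 | tert-butyl carbonate of 25 at the C10 oxygen | C=C(C)[C@H](Cc1oc(Br)cc1C(=O)OC)C/C=C(/C(=O)OC)[C@H](O[Si](C)(C)C(C)(C)C)[C@H](OC(=O)OC(C)(C)C)CC(C)=C
F3 | step 15 | cyclic iodocarbonate: 1,3-dioxan-2-one spanning the C10 and C8 oxygens, C8 bearing CH3 and CH2I | C=C(C)[C@H](Cc1oc(Br)cc1C(=O)OC)C/C=C(/C(=O)OC)[C@H](O[Si](C)(C)C(C)(C)C)[C@H]2C[C@@](C)(CI)OC(=O)O2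
F4 | step 6 | methyl 2-[(2R)-4,4-dimethoxy-2-(prop-1-en-2-yl)butyl]-5-(4,4,5,5-tetramethyl-1,3,2-dioxaborolan-2-yl)furan-3-carboxylate | C=C(C)[C@H](Cc1oc(B2OC(C)(C)C(C)(C)O2)cc1C(=O)OC)CC(OC)OC
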